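**Retrosynthetic overview**
1. 35 ⇐ 33: the C11 hydroxymethyl (Stille coupling on a C4 enol triflate) and the C10 p-coumarate go on last; 28 ⇐ 24: the C1 (S)-3-methylpentanoate is put on the lactol of a cis-fused 4-oxo pyranone.
2. The strategy rests on ring A (C1, O2, C3, C4, C5, C9: acyloxy acetal at C1, enol ether C3=C4, both fusion carbons). It is the oxidised form of a 2-(hydroxymethyl)furan with furan carbons C4, C5, C9, C1 and carbinol carbon C3, so 23 ⇐ 21 by Achmatowicz ring expansion.
3. C5 and C9 stay sp2 from 20 to 23 and are set together by one syn hydrogenation (23 → 24).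
4. Ring B (C5–C9) ⇐ iodine–lithium exchange and addition of C9 to the C8 ketone of dioxanone 17 (C8 set from C7); the C6–C7 bond and C7 ⇐ SAMP-hydrazone alkylation of 2,2-dimethyl-1,3-dioxan-5-one with furylmethyl bromide 9, made from 3,4-dibromofuran.
5. Ring order: furan and dioxane rings are bought, ring B closes in step 10, ring A in step 12.

Key step: step 12

Conventions: iridoid numbering is used for the skeleton in all intermediates (C1 acetal, O2, C3, C4, C5 and C9 fusion, C6, C7, C8, C10 on C8, C11 on C4); β is the face of H5 and H9 in the target.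

Assumption: the SAMP azaenolate of the dioxanone is alkylated with its usual sense of induction, which gives the (S) centre needed for C7; the antipodal auxiliary RAMP would be used if the sense proved opposite.

**Route**

Step 1
Reactants: 1 3,4-dibromofuran
Product: 4 (3,4-dibromofuran-2-yl)methanol, via 3,4-dibromo-2-furyllithium 2 (not isolated), via 3,4-dibromofuran-2-carbaldehyde 3 (not isolated)
Conditions: LiN(iPr)2 (1.05 equiv), THF, −78 °C; DMF, −78 °C; then MeOH, NaBH4, −78 → 0 °C
Reagents that add atoms: N,N-dimethylformamide, CN(C)C=O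
Why: Directed ortho-lithiation at one of the two equivalent α-positions (the proton between ring oxygen and bromine is the most acidic), formylation with DMF and in-flask borohydride reduction of the aldehyde install the carbinol carbon that becomes C3 without touching either bromine.

Step 2
Reactants: 4 (3,4-dibromofuran-2-yl)methanol
Product: 6 4-bromo-2-(hydroxymethyl)furan-3-carbaldehyde, via dilithiated furylmethanolate 5 (not isolated)
Conditions: MeLi (1.0 equiv), THF, −78 °C; n-BuLi (1.05 equiv), −78 °C; DMF, −78 → 0 °C; H2O
Reagents that add atoms: N,N-dimethylformamide, CN(C)C=O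
Why: Alkoxide-directed bromine–lithium exchange, in which the lithium alkoxide formed by MeLi holds n-BuLi beside the neighbouring C–Br and chelates the resulting 3-furyllithium, so exchange takes place at the bromine next to the CH2O arm and formylation puts the future C6 on that carbon.

Step 3
Reactants: 6 4-bromo-2-(hydroxymethyl)furan-3-carbaldehyde
Product: 7 (4-bromo-3-formylfuran-2-yl)methyl pivalate
Conditions: PivCl, pyridine, DMAP (cat.), CH2Cl2, 0 °C
Reagents that add atoms: pivaloyl chloride, CC(C)(C)C(=O)Cl
Why: Acylation of the primary alcohol; the pivalate has no α-hydrogen and a shielded carbonyl, so it survives the azaenolate and the low-temperature halogen–lithium exchanges ahead and can later be removed by hydride without touching a silyl ether or the acetonide.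

Step 4
Reactants: 7 (4-bromo-3-formylfuran-2-yl)methyl pivalate
Product: 8 [4-bromo-3-(hydroxymethyl)furan-2-yl]methyl pivalate
Conditions: NaBH4, MeOH/THF, −20 °C
Reagents that add atoms: none
Why: Chemoselective borohydride reduction of the aldehyde in the presence of the hindered ester.

Step 5
Reactants: 8 [4-bromo-3-(hydroxymethyl)furan-2-yl]methyl pivalate
Product: 9 [4-bromo-3-(bromomethyl)furan-2-yl]methyl pivalate
Conditions: CBr4, PPh3, CH2Cl2, 0 °C
Reagents that add atoms: tetrabromomethane, BrC(Br)(Br)Br
Why: Appel bromination of the primary alcohol under neutral conditions, the 3-furylmethyl bromide being used directly in step 7.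

Step 6
Reactants: 10 2,2-dimethyl-1,3-dioxan-5-one; 11 (S)-1-amino-2-(methoxymethyl)pyrrolidine (SAMP)
Product: 12 SAMP hydrazone of 2,2-dimethyl-1,3-dioxan-5-one
Conditions: benzene, reflux, Dean–Stark trap
Reagents that add atoms: none
Why: Hydrazone formation by condensation with azeotropic removal of water, which attaches the auxiliary that will control C7.

Step 7
Reactants: 12 SAMP hydrazone of 2,2-dimethyl-1,3-dioxan-5-one; 9 [4-bromo-3-(bromomethyl)furan-2-yl]methyl pivalate
Product: 14 SAMP hydrazone of (4S)-4-{[4-bromo-2-(pivaloyloxymethyl)furan-3-yl]methyl}-2,2-dimethyl-1,3-dioxan-5-one, via lithium azaenolate 13 (not isolated)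
Conditions: t-BuLi (1.05 equiv), THF, −78 °C; then 9, −100 → −78 °C; pH 7 buffer
Reagents that add atoms: none
Why: Enders SAMP-hydrazone alkylation, in which the lithium azaenolate chelated by the methoxymethyl group is alkylated by the furylmethyl bromide on its open face, forming the C6–C7 bond and setting the (S) configuration of the future C7.

Step 8
Reactants: 14 bromo hydrazone
Product: 16 SAMP hydrazone of (4S)-4-{[4-iodo-2-(pivaloyloxymethyl)furan-3-yl]methyl}-2,2-dimethyl-1,3-dioxan-5-one, via furyllithium hydrazone 15 (not isolated)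
Conditions: t-BuLi (2.1 equiv), THF, −100 °C; I2, −100 → −78 °C
Reagents that add atoms: iodine (I2), [I][I]
Why: Bromine–lithium exchange in the absence of any carbonyl group followed by iodination of the 3-furyllithium swaps bromine for iodine, so that the later exchange can outrun attack on the ketone; hydrazone and pivalate are inert for the few minutes needed at −100 °C.

Step 9
Reactants: 16 iodo hydrazone
Product: 17 (4S)-4-{[4-iodo-2-(pivaloyloxymethyl)furan-3-yl]methyl}-2,2-dimethyl-1,3-dioxan-5-one
Conditions: sat. aq. (CO2H)2, Et2O, rt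
Reagents that add atoms: water, O
Why: Biphasic oxalic acid hydrolysis, the standard racemisation-free cleavage of α-alkylated dioxanone hydrazones, liberates the ketone, leaves acetonide and pivalate intact and returns the auxiliary as its oxalate.

Step 10
Reactants: 17 iodo ketone
Product: 20 tricyclic furan with 8α-OSiEt3 and the C3 oxygen as pivalate, via furyllithium ketone 18 (not isolated), via tricyclic lithium alkoxide 19 (not isolated)
Conditions: n-BuLi (1.05 equiv), THF, −100 °C; then Et3SiOTf, −78 → −20 °C
Reagents that add atoms: triethylsilyl trifluoromethanesulfonate, CC[Si](CC)(CC)OS(=O)(=O)C(F)(F)F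
Why: Parham-type cyclisation in which iodine–lithium exchange is faster than addition of n-BuLi to the ketone and the 3-furyllithium adds 5-exo-trig to the C8 carbonyl from the face that carries the C6 tether, so ring B is cis-fused to the dioxane (C10 and 7-O β, 8-O α, 8R), and the tertiary alkoxide is silylated in the same flask.

Step 11
Reactants: 20 tricyclic furan pivalate
Product: 21 furfuryl alcohol precursor (C3–OH free; 8α-OSiEt3; 7,10-O-isopropylidene)
Conditions: iBu2AlH (2.5 equiv), CH2Cl2, −78 °C; aq. sodium potassium tartrate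
Reagents that add atoms: none
Why: Reductive cleavage of the pivalate frees the furfuryl hydroxyl, the only group changed because silyl ether, acetonide and furan do not react with the hydride at −78 °C.

Step 12
Reactants: 21 furfuryl alcohol precursor
Product: 23 pyranone lactol (1-OH lactol; 4-oxo; C5=C9 enone; 8α-OSiEt3; 7,10-O-isopropylidene), via open-chain ene-dicarbonyl 22 (not isolated)
Conditions: NBS (1.05 equiv), NaHCO3, NaOAc, THF/H2O (4:1), 0 °C
Reagents that add atoms: water, O
Why: Achmatowicz rearrangement: electrophilic bromine adds to one α-carbon of the furan, water adds to the other, and the bromo hemiketal collapses with loss of bromide to the ene-dicarbonyl 22 (C4 ketone, C1 aldehyde, C5=C9 held cis by ring B). The primary C3 hydroxyl then adds to the C1 aldehyde, a 6-exo-trig lactolisation that forms the C1–O2 bond and closes ring A (C1, O2, C3, C4, C5, C9). The closest known reaction type is the NBS-mediated oxidative ring expansion of 2-furylcarbinols to 6-hydroxy-2H-pyran-3(6H)-ones. The one new stereocentre, the C1 lactol carbon, is under thermodynamic control because it epimerises through 22; the β-hydroxyl anomer drawn is expected (pseudo-axial hydroxyl on the face away from the 8-silyloxy group), and the centre is fixed only in step 14. The selectivity needed is oxidation of the furan alone, secured because it is the only electron-rich π-system, the sole free hydroxyl is the one that must cyclise, and the bicarbonate–acetate buffer keeps HBr from the acetonide and the silyl ether.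

Step 13
Reactants: 23 pyranone lactol
Product: 24 saturated keto lactol (H5 and H9 β; cis-fused; 1β-OH)
Conditions: H2 (10 atm), [Ir(cod)(PCy3)(py)]PF6 (10 mol %), CH2Cl2, rt
Reagents that add atoms: none
Why: Directed homogeneous hydrogenation with Crabtree's catalyst, in which the cationic iridium is held on the β-face by the hydroxyl of the β-lactol anomer and the dioxane oxygens while the pseudo-axial 8-OSiEt3 screens the α-face, so both hydrogens add syn from the β-face and C5 and C9 are set together as the cis ring fusion.

Step 14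
Reactants: 24 saturated keto lactol; 25 (S)-3-methylpentanoic acid
Product: 26 C1 (S)-3-methylpentanoate of the 4-oxo pyranone (1β-acyloxy)
Conditions: EDC·HCl, DMAP (cat.), CH2Cl2, 0 °C
Reagents that add atoms: none
Why: Steglich esterification of the lactol, whose anomers interconvert through the hydroxy aldehyde; the β-hydroxyl, on the convex face and anti to the C8 quaternary centre, is the one acylated, which fixes C1 with the acyloxy group cis to H9.

Step 15
Reactants: 26 C1 ester ketone
Product: 28 C3=C4 enol triflate, via potassium C3–C4 enolate 27 (not isolated)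
Conditions: KN(SiMe3)2 (1.1 equiv) added to 26 and 2-[N,N-bis(trifluoromethylsulfonyl)amino]-5-chloropyridine (Comins' reagent), THF, −78 °C
Reagents that add atoms: Comins' reagent, FC(F)(F)S(=O)(=O)N(c1ccc(Cl)cn1)S(=O)(=O)C(F)(F)F
Why: Kinetic enolisation by a bulky amide base removes a proton from the exposed C3 methylene and not the ring-fusion C5–H lying under the dioxane, and O-sulfonylation of the enolate as it forms gives the C3=C4 enol triflate, after which C5 can no longer epimerise.

Step 16
Reactants: 28 enol triflate
Product: 29 7,8,10-triol enol triflate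
Conditions: CF3CO2H/H2O/THF (1:1:3), 0 °C → rt
Reagents that add atoms: none
Why: Acid hydrolysis of the isopropylidene ketal and of the tertiary silyl ether at the one stage where it is safe, since the enol ether is deactivated by the triflate, the anomeric ester tolerates aqueous acid and a C1–O10 internal acetal would be trans-fused and cannot form.

Step 17
Reactants: 30 p-coumaric acid
Product: 32 (E)-4-(tert-butyldimethylsilyloxy)cinnamic acid, via bis-silylated coumarate 31 (not isolated)
Conditions: TBSCl (2.2 equiv), imidazole, DMF, rt; then AcOH/THF/H2O, rt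
Reagents that add atoms: tert-butyldimethylsilyl chloride, CC(C)(C)[Si](C)(C)Cl
Why: Silylation of phenol and acid followed by selective hydrolysis of the labile silyl ester masks the phenol so that it cannot compete in the esterification.

Step 18
Reactants: 29 triol enol triflate; 32 O-silyl coumaric acid
Product: 33 C10 O-silyl-p-coumarate enol triflate
Conditions: EDC·HCl, DMAP (cat.), CH2Cl2, −10 → 0 °C
Reagents that add atoms: none
Why: Steglich esterification selective for the primary C10 hydroxyl over the secondary C7 and tertiary C8 hydroxyls.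

Step 19
Reactants: 33 C10 coumarate enol triflate
Product: 34 O-silyl target with C11 hydroxymethyl on C4
Conditions: Bu3SnCH2OH, Pd(PPh3)4 (10 mol %), LiCl, 1,4-dioxane, 90 °C
Reagents that add atoms: (tributylstannyl)methanol, CCCC[Sn](CCCC)(CCCC)CO
Why: Stille coupling of the enol triflate with (tributylstannyl)methanol, in which the α-oxygenated CH2OH group transfers in preference to butyl, installs C11 with its hydroxyl free while free hydroxyls, esters and the (E)-cinnamate are tolerated.

Step 20
Reactants: 34 O-silyl target
Product: 35 target CNP0241834.1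
Conditions: Bu4NF, AcOH (1:1), THF, 0 °C
Reagents that add atoms: none
Why: Buffered fluoride cleavage of the aryl silyl ether is fast at 0 °C and should leave the acyloxy acetal, the enol ether, the allylic alcohol and the cinnamate untouched.

**Compound list**

1 | 3,4-dibromofuran | Brc1cocc1Br | starting material
2 | 3,4-dibromo-2-furyllithium | [Li]c1occ(Br)c1Br | intermediate
3 | 3,4-dibromofuran-2-carbaldehyde | O=Cc1occ(Br)c1Br | intermediate
4 | (3,4-dibromofuran-2-yl)methanol | OCc1occ(Br)c1Br | intermediate
5 | lithium (4-bromo-3-lithiofuran-2-yl)methanolate | [Li]OCc1occ(Br)c1[Li] | intermediate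
6 | 4-bromo-2-(hydroxymethyl)furan-3-carbaldehyde | OCc1occ(Br)c1C=O | intermediate
7 | (4-bromo-3-formylfuran-2-yl)methyl pivalate | CC(C)(C)C(=O)OCc1occ(Br)c1C=O | intermediate
8 | [4-bromo-3-(hydroxymethyl)furan-2-yl]methyl pivalate | CC(C)(C)C(=O)OCc1occ(Br)c1CO | intermediate
9 | [4-bromo-3-(bromomethyl)furan-2-yl]methyl pivalate | CC(C)(C)C(=O)OCc1occ(Br)c1CBr | intermediate
10 | 2,2-dimethyl-1,3-dioxan-5-one | CC1(C)OCC(=O)CO1 | starting material
11 | (S)-1-amino-2-(methoxymethyl)pyrrolidine (SAMP) | COC[C@@H]1CCCN1N | starting material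
12 | (S)-N-(2,2-dimethyl-1,3-dioxan-5-ylidene)-2-(methoxymethyl)pyrrolidin-1-amine | COC[C@@H]1CCCN1N=C1COC(C)(C)OC1 | intermediate
13 | lithium azaenolate of 12 | COC[C@@H]1CCCN1N([Li])C1=COC(C)(C)OC1 | intermediate
14 | SAMP hydrazone of (4S)-4-{[4-bromo-2-(pivaloyloxymethyl)furan-3-yl]methyl}-2,2-dimethyl-1,3-dioxan-5-one | COC[C@@H]1CCCN1N=C1COC(C)(C)O[C@H]1Cc1c(Br)coc1COC(=O)C(C)(C)C | intermediate
15 | 4-lithiofuran analogue of 14 | COC[C@@H]1CCCN1N=C1COC(C)(C)O[C@H]1Cc1c([Li])coc1COC(=O)C(C)(C)C | intermediate
16 | 4-iodofuran analogue of 14 | COC[C@@H]1CCCN1N=C1COC(C)(C)O[C@H]1Cc1c(I)coc1COC(=O)C(C)(C)C | intermediate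
17 | (4S)-4-{[4-iodo-2-(pivaloyloxymethyl)furan-3-yl]methyl}-2,2-dimethyl-1,3-dioxan-5-one | CC1(C)OCC(=O)[C@H](Cc2c(I)coc2COC(=O)C(C)(C)C)O1 | intermediate
18 | 4-lithiofuran analogue of 17 | CC1(C)OCC(=O)[C@H](Cc2c([Li])coc2COC(=O)C(C)(C)C)O1 | intermediate
19 | lithium 8-alkoxide of the tricyclic furan (ring B closed; 7-O and C10 β; 8-O α) | CC(C)(C)C(=O)OCc1occ2c1C[C@@H]3OC(C)(C)OC[C@]23O[Li] | intermediate
20 | tricyclic furan: 5,6-dihydro-4H-cyclopenta[c]furan cis-fused at C7–C8 to a 2,2-dimethyl-1,3-dioxane (7S,8R), 8α-OSiEt3, pivaloyloxymethyl on furan C4 | CC(C)(C)C(=O)OCc1occ2c1C[C@@H]3OC(C)(C)OC[C@]23O[Si](CC)(CC)CC | intermediate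
21 | key-step precursor: as 20 with free hydroxymethyl (C3–OH) on furan C4 | OCc1occ2c1C[C@@H]3OC(C)(C)OC[C@]23O[Si](CC)(CC)CC | intermediate
22 | open-chain ene-dicarbonyl: C4 hydroxymethyl ketone and C1 aldehyde cis on the C5=C9 cyclopentene | OCC(=O)C1=C(C=O)[C@@]2(O[Si](CC)(CC)CC)COC(C)(C)O[C@H]2C1 | intermediate
23 | key-step product: pyranone lactol, 1β-OH (equilibrating), 4-oxo, C5=C9, 8α-OSiEt3, 7,10-O-isopropylidene | O[C@@H]1OCC(=O)C2=C1[C@@]3(O[Si](CC)(CC)CC)COC(C)(C)O[C@H]3C2 | intermediate
24 | saturated keto lactol (1R,5S,7S,8R,9S): H5 and H9 β, cis-fused, 1β-OH | O[C@@H]1OCC(=O)[C@H]2C[C@@H]3OC(C)(C)OC[C@]3(O[Si](CC)(CC)CC)[C@@H]12 | intermediate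
25 | (S)-3-methylpentanoic acid | CC[C@H](C)CC(=O)O | starting material
26 | 1β-O-[(S)-3-methylpentanoyl] 4-oxo pyranone (1S,5S,7S,8R,9S) | CC[C@H](C)CC(=O)O[C@@H]1OCC(=O)[C@H]2C[C@@H]3OC(C)(C)OC[C@]3(O[Si](CC)(CC)CC)[C@@H]12 | intermediate
27 | potassium C3=C4 enolate of 26 | CC[C@H](C)CC(=O)O[C@@H]1OC=C(O[K])[C@H]2C[C@@H]3OC(C)(C)OC[C@]3(O[Si](CC)(CC)CC)[C@@H]12 | intermediate
28 | C4 enol triflate (C3=C4) of 26 | CC[C@H](C)CC(=O)O[C@@H]1OC=C(OS(=O)(=O)C(F)(F)F)[C@H]2C[C@@H]3OC(C)(C)OC[C@]3(O[Si](CC)(CC)CC)[C@@H]12 | intermediate
29 | 7β,8α,10-triol enol triflate | CC[C@H](C)CC(=O)O[C@@H]1OC=C(OS(=O)(=O)C(F)(F)F)[C@H]2C[C@H](O)[C@](O)(CO)[C@@H]12 | intermediate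
30 | p-coumaric acid | OC(=O)/C=C/c1ccc(O)cc1 | starting material
31 | tert-butyldimethylsilyl (E)-4-(tert-butyldimethylsilyloxy)cinnamate | CC(C)(C)[Si](C)(C)OC(=O)/C=C/c1ccc(O[Si](C)(C)C(C)(C)C)cc1 | intermediate
32 | (E)-4-(tert-butyldimethylsilyloxy)cinnamic acid | OC(=O)/C=C/c1ccc(O[Si](C)(C)C(C)(C)C)cc1 | intermediate
33 | 10-O-[(E)-4-(silyloxy)cinnamoyl] 7,8-diol enol triflate | CC[C@H](C)CC(=O)O[C@@H]1OC=C(OS(=O)(=O)C(F)(F)F)[C@H]2C[C@H](O)[C@](O)(COC(=O)/C=C/c3ccc(O[Si](C)(C)C(C)(C)C)cc3)[C@@H]12 | intermediate
34 | O-(tert-butyldimethylsilyl) ether of the target at the phenol | CC[C@H](C)CC(=O)O[C@@H]1OC=C(CO)[C@H]2C[C@H](O)[C@](O)(COC(=O)/C=C/c3ccc(O[Si](C)(C)C(C)(C)C)cc3)[C@@H]12 | intermediate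
35 | CNP0241834.1, (1S,5S,7S,8R,9S) in iridoid numbering, (3S) in the ester | CC[C@H](C)CC(=O)O[C@@H]1OC=C(CO)[C@H]2C[C@H](O)[C@](O)(COC(=O)/C=C/c3ccc(O)cc3)[C@@H]12 | target

**Step count and risks**

Total: 20 steps. Longest linear sequence: 18 steps (1–5, 7–16, 18–20).

Steps most likely to fail:

1. Step 13. Hydrogen may be delivered to the α-face, the tetrasubstituted electron-poor double bond may not turn over, or iridium may isomerise the lactol by internal hydrogen transfer. The fallback sets out from 23 and uses a polar hydride addition in place of hydrogenation. The lactol is oxidised with Dess–Martin periodinane (NaHCO3, CH2Cl2, 0 °C) to the ene keto lactone F1, in which C1 is no longer a stereocentre and the double bond is doubly activated. Li[HB(sBu)3] in THF at −78 °C should add hydride in conjugate fashion to C9, anti to the pseudo-axial allylic C8–O bond, giving the lithium enolate lactone F2, which masks the C4 ketone. In the same flask iBu2AlH at −78 °C reduces the δ-lactone to the lactol, and aqueous tartrate work-up protonates C5, which can equilibrate to the cis fusion. The route is rejoined at 24.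

2. Step 12. The strained 3,4-fused trialkylfuran may be brominated further, or the acetonide may be lost if the buffer is overrun. The fallback sets out from 21 and replaces the bromonium pathway by a cycloaddition. Dye-sensitised photooxygenation (O2, visible light, methylene blue, CH2Cl2, −78 °C) adds singlet oxygen across the two furan α-carbons to give the furan endoperoxide F3. Reduction with Me2S gives the same ene-dicarbonyl 22, which lactolises, and the route is rejoined at 23.

3. Step 19. Transmetalation of the sp3 hydroxymethyl group may be slow, with protodestannylation or thermal degradation of the acyloxy acetal at 90 °C. The fallback sets out from 33 and builds C11 by carbonylation instead. Reductive carbonylation of the triflate (CO 1 atm, Pd(PPh3)4, Bu3SnH added slowly, THF, 50 °C) gives the C11 aldehyde F4, a β-alkoxy enal. Luche reduction (NaBH4, CeCl3·7H2O, MeOH, −78 °C) is selective for the aldehyde over the esters and the cinnamate, and the route is rejoined at 34.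

**Further compounds**

F1 | step 13 | ene keto lactone (C1 lactone of 23) | O=C1OCC(=O)C2=C1[C@@]3(O[Si](CC)(CC)CC)COC(C)(C)O[C@H]3C2
F2 | step 13 | lithium C4 enolate of the saturated 1-oxo lactone (H9 β) | O=C1OCC(O[Li])=C2C[C@@H]3OC(C)(C)OC[C@]3(O[Si](CC)(CC)CC)[C@@H]12
F3 | step 12 | furan endoperoxide of 21 | OCC12OOC(O1)C1=C2C[C@@H]2OC(C)(C)OC[C@]12O[Si](CC)(CC)CC
F4 | step 19 | C11 aldehyde (4-formyl enol ether) | CC[C@H](C)CC(=O)O[C@@H]1OC=C(C=O)[C@H]2C[C@H](O)[C@](O)(COC(=O)/C=C/c3ccc(O[Si](C)(C)C(C)(C)C)cc3)[C@@H]12
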